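**Retrosynthetic overview**
- Last step: O-demethylation of the ring A methyl ether. The methyl group keeps ring A an ether, so only ring B reacts as a phenol during bromination.
- Ring B is not taken from an arene. It is traced back to a 2-aryloxycyclohex-2-enone. One brominative aromatisation puts Br on C3 (enol-ether carbon) and on C4 and C6 (enol/phenol carbons), which are the three brominated positions.
- Key disconnection: the inter-ring C–O bond, cut at the ketone α-carbon. This carbon becomes the ortho carbon of phenol ring B and is by nature a donor, like the phenol oxygen it must join. It is used with reversed polarity as an enolonium equivalent, 2,3-epoxycyclohexanone, and is attacked by 5-bromo-2-methoxyphenoxide.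
- Ring order: ring A is bought complete with its bromine. The ring B carbocycle is bought non-aromatic and is aromatised after the coupling. No ring closure is needed.

Assumption: the target has no stereocentre and no configurationally stable axis, so it is one achiral compound and no step needs stereocontrol. The two rings are joined only through oxygen, so that C–O bond is the strategic bond.

**Step 1**
Reactants: 1 (±)-2,3-epoxycyclohexan-1-one (7-oxabicyclo[4.1.0]heptan-2-one, racemic, cis-fused epoxide); 2 5-bromo-2-methoxyphenol
Product: 4 2-(5-bromo-2-methoxyphenoxy)cyclohex-2-en-1-one, via trans-hydroxy ketone 3 (not isolated)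
Conditions: 2 (1.0 equiv), 1 (1.3 equiv), KH (0.2 equiv), THF–DMPU (4:1), 65 °C, 16 h
Reagents that add atoms: none
Why: The phenoxide opens the α,β-epoxy ketone by SN2 attack at C2, the carbonyl-flanked carbon that serves here as an enolonium (a2) equivalent although a ketone α-carbon is normally a donor, giving trans-hydroxy ketone 3 (inversion at C2), which loses water by E1cB elimination and regenerates the base (the known aryloxyenone synthesis from epoxy ketones and phenols); both transient stereocentres vanish and the target has none.

**Step 2**
Reactants: 4 2-(5-bromo-2-methoxyphenoxy)cyclohex-2-en-1-one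
Product: 9 3,4,6-tribromo-2-(5-bromo-2-methoxyphenoxy)phenol, via 3-bromoenone 5 (not isolated), via 3,6-dibromoenone 6 (not isolated), via ring B monobromophenol 7 (not isolated), via ring B dibromophenol 8 (not isolated)
Conditions: Br2 (1.0 equiv), NaOAc (1.2 equiv), AcOH–ClCH2CH2Cl (1:1), 0 °C, 1 h; then Br2 (3.05 equiv), 0 → 65 °C, 4 h
Reagents that add atoms: bromine, BrBr
Why: Proposed new method: this is a temperature-staged one-flask merger of three known reaction types, reasoned as follows: at 0 °C under acetate buffer ketone enolisation is slow, so the first Br2 attacks only the C2=C3 enol-ether bond at C3 and the aryloxy-stabilised cation loses the C3 proton to give vinyl bromide 5 (closest known type: bromination–dehydrobromination of 2-alkoxy- and 2-acyloxy-enones and of diosphenols to their 3-bromo derivatives); on warming, HBr-catalysed enolisation gives α'-bromide 6, which expels HBr and tautomerises to phenol 7 (closest known type: bromination–dehydrobromination aromatisation of cyclohexenones), and 7 undergoes electrophilic aromatic bromination para (8) and then ortho (9) to its OH; because C4 and C6 are the only carbons that an enol, dienol or phenol can offer to Br2 and both carry Br in 9, the order of the late events does not matter, C5 is never activated, and ring A (position para to OMe blocked, other oxygen tied to an electron-poor ring) should be left alone at exact stoichiometry.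

**Step 3**
Reactants: 9 3,4,6-tribromo-2-(5-bromo-2-methoxyphenoxy)phenol
Product: 11 3,4,6-tribromo-2-(5-bromo-2-hydroxyphenoxy)phenol, via bis(dibromoboryl) ether 10 (not isolated)
Conditions: BBr3 (3.0 equiv), CH2Cl2, –78 → 23 °C, 12 h; then H2O, 0 °C
Reagents that add atoms: none
Why: This is a Lewis acid-mediated aryl methyl ether cleavage in which BBr3 binds the methoxy oxygen, bromide removes the methyl group by SN2, the free phenol is borylated as well (10) and water hydrolyses both B–O bonds, while the diaryl ether and the four aryl C–Br bonds are inert to BBr3 at or below 23 °C.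

**Compound list**
1 | (±)-2,3-epoxycyclohexan-1-one (racemic, cis-fused; one enantiomer drawn) | O=C1CCC[C@@H]2O[C@H]12 | starting material
2 | 5-bromo-2-methoxyphenol | COc1ccc(Br)cc1O | starting material
3 | (±)-trans-2-(5-bromo-2-methoxyphenoxy)-3-hydroxycyclohexan-1-one (racemic; one enantiomer drawn) | O=C1CCC[C@H](O)[C@H]1Oc1cc(Br)ccc1OC | intermediate
4 | 2-(5-bromo-2-methoxyphenoxy)cyclohex-2-en-1-one | O=C1CCCC=C1Oc1cc(Br)ccc1OC | intermediate
5 | 3-bromo-2-(5-bromo-2-methoxyphenoxy)cyclohex-2-en-1-one | O=C1CCCC(Br)=C1Oc1cc(Br)ccc1OC | intermediate
6 | (±)-3,6-dibromo-2-(5-bromo-2-methoxyphenoxy)cyclohex-2-en-1-one (racemic at C6) | O=C1C(Br)CCC(Br)=C1Oc1cc(Br)ccc1OC | intermediate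
7 | 3-bromo-2-(5-bromo-2-methoxyphenoxy)phenol | COc1ccc(Br)cc1Oc1c(O)cccc1Br | intermediate
8 | 3,4-dibromo-2-(5-bromo-2-methoxyphenoxy)phenol | COc1ccc(Br)cc1Oc1c(O)ccc(Br)c1Br | intermediate
9 | 3,4,6-tribromo-2-(5-bromo-2-methoxyphenoxy)phenol | COc1ccc(Br)cc1Oc1c(O)c(Br)cc(Br)c1Br | intermediate
10 | bis(dibromoboryl) ether of the target (both phenol oxygens carry BBr2) | BrB(Br)Oc1ccc(Br)cc1Oc1c(OB(Br)Br)c(Br)cc(Br)c1Br | intermediate
11 | 3,4,6-tribromo-2-(5-bromo-2-hydroxyphenoxy)phenol (achiral) | Oc1ccc(Br)cc1Oc1c(O)c(Br)cc(Br)c1Br | target

**Total step count:** 3. **Longest linear sequence:** 3.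

**Steps most likely to fail**

Step 2 is the most likely to fail.
- If ketone enolisation competes in the cold stage, ring B aromatises before C3 is brominated. That gives the 4,6-dibromophenol without the C3 bromine, and the unused Br2 then over-brominates.
- Hot Br2 may also attack ring A para to the ether oxygen.

The fallback sets out from 4 and comes back at 9. Bromine is no longer the dehydrogenating agent, and each event gets its own reagent. 4 is treated with Br2 (1.0 equiv, CH2Cl2, 0 °C) and then Et3N, and 5 is isolated. Kinetic deprotonation at C6 with LiN(SiMe3)2 and trapping with Me3SiCl (THF, –78 °C) gives 1-bromo-2-(5-bromo-2-methoxyphenoxy)-3-(trimethylsilyloxy)cyclohexa-1,3-diene F1. DDQ (toluene, 23 °C) takes two hydrogens from this cyclohexadiene to give [3-bromo-2-(5-bromo-2-methoxyphenoxy)phenoxy]trimethylsilane F2. Dilute aqueous HCl in THF frees 7, which is now isolated. Benzyltrimethylammonium tribromide (2.05 equiv, CH2Cl2–MeOH, 23 °C) brominates phenols but not deactivated aryl ethers, and it takes 7 through 8 to 9.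

Step 1 is second.
- The hindered ortho-methoxy phenoxide may attack C3 instead of C2.
- The base may isomerise 1 to the diosphenol or oligomerise it faster than the coupling runs.

The fallback sets out from 2 and comes back at 5. C2 of ring B stays the electrophile, but as a rhodium carbenoid of a 1,3-dione instead of an epoxide carbon. Cyclohexane-1,3-dione and PhI(OAc)2 (KOH, MeOH, 0 °C) give 3-oxo-2-(phenyliodonio)cyclohex-1-en-1-olate F3. This ylide, 2 and Rh2(OAc)4 (1 mol %) in CH2Cl2 at 23 °C give, by O–H insertion, 2-(5-bromo-2-methoxyphenoxy)-3-hydroxycyclohex-2-en-1-one F4, the enol of the 1,3-dione. Ph3PBr2/Et3N (MeCN, 23 °C) turns this vinylogous acid into the vinylogous acid bromide 5, which places the C3 bromine without any regiochemical question. Isolated 5 then enters the warm stage of step 2 (Br2, 3.05 equiv).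

Step 3 is the least risky. It could still suffer from incomplete cleavage next to the bulky aryloxy group, or from acid-induced bromine loss or migration in the polybromophenol.

The fallback sets out from 9 and comes back at 11. The methyl carbon is attacked by a soft nucleophile instead of the ether oxygen being activated by an acid. NaSEt (4 equiv, DMF, 100 °C) first forms the ring B phenoxide, which shields that ring from substitution. It then removes CH3 by SN2 to give disodium 4-bromo-2-(2,3,5-tribromo-6-oxidophenoxy)phenolate F5, which 1 M HCl converts into 11.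

**Further compounds**
F1 | step 2 | 1-bromo-2-(5-bromo-2-methoxyphenoxy)-3-(trimethylsilyloxy)cyclohexa-1,3-diene | C[Si](C)(C)OC1=CCCC(Br)=C1Oc1cc(Br)ccc1OC
F2 | step 2 | [3-bromo-2-(5-bromo-2-methoxyphenoxy)phenoxy]trimethylsilane | C[Si](C)(C)Oc1cccc(Br)c1Oc1cc(Br)ccc1OC
F3 | step 1 | 3-oxo-2-(phenyliodonio)cyclohex-1-en-1-olate | O=C1CCCC([O-])=C1[I+]c1ccccc1
F4 | step 1 | 2-(5-bromo-2-methoxyphenoxy)-3-hydroxycyclohex-2-en-1-one | O=C1CCCC(O)=C1Oc1cc(Br)ccc1OC
F5 | step 3 | disodium 4-bromo-2-(2,3,5-tribromo-6-oxidophenoxy)phenolate | [Na+].[Na+].[O-]c1ccc(Br)cc1Oc1c([O-])c(Br)cc(Br)c1Br
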